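**Retrosynthetic overview**

1. Target 27 ⇒ C7–O ester bond: azaphilone alcohol 15 (phenol masked as a triisopropylsilyl ether) + (2E,4S)-2,4-dimethyldec-2-enoic acid 24 (Evans methylation, Wittig olefination).
2. The strategy rests on the C6(=O)–C7(OH)(CH3)–C8(=O) array of carbocyclic ring A. This 2-hydroxy-2-methyl-1,3-dione is the α-ketol isomer of a 2-acetyl-2-hydroxy ketone in a ring one carbon smaller, so 15 ⇒ (6S)-6-acetyl-6-hydroxycyclopenta[c]pyran-7-one 14 by a ring-expanding 1,2-acyl shift that forms C7–C8 and relays C6 to C7.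
3. 14 ⇒ β-diketone 13 (catalytic asymmetric α-hydroxylation) ⇒ ketone 12 (C6 acetylation) ⇒ 11 (C5 chlorination).
4. 11 ⇒ enynal 10 (cycloisomerisation closes pyran ring B) ⇒ aryl alkyne 5 + chloro enal 9 (Sonogashira); 5 from 2-bromo-3-methylphenol, 9 from cyclopentane-1,3-dione.
5. Ring order: five-membered carbocycle (bought) → pyran ring B (step 7) → ring A by one-carbon enlargement (step 11).

Key step: step 11

Ar = 2-methyl-6-{[tri(propan-2-yl)silyl]oxy}phenyl throughout. The phenol is carried as its triisopropylsilyl ether because it must survive methanolic K2CO3, the Lewis acids and the final acylation, and leave with fluoride.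

Assumption: the sense of induction of the hydroxylation catalyst on this new β-diketone cannot be derived with certainty; the ligand enantiomer is taken to be the one that gives (6S)-14, and the configuration is to be checked by anomalous-dispersion X-ray analysis of 14 (Cl, Si).

**Step 1**
Reactants: 1 2-bromo-3-methylphenol
Product: 2 (2-bromo-3-methylphenoxy)tri(propan-2-yl)silane
Conditions: TIPSCl, imidazole, DMF, rt
Reagents that add atoms: triisopropylsilyl chloride, CC(C)[Si](Cl)(C(C)C)C(C)C
Why: Imidazole-promoted silylation of a phenol gives the aryl silyl ether.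

**Step 2**
Reactants: 2 (2-bromo-3-methylphenoxy)tri(propan-2-yl)silane; 3 ethynyltrimethylsilane
Product: 4 trimethyl[(Ar)ethynyl]silane
Conditions: Pd(PhCN)2Cl2 (3 mol%), [HP(t-Bu)3]BF4 (6 mol%), CuI (2 mol%), i-Pr2NH, dioxane, rt to 45 °C
Reagents that add atoms: none
Why: Sonogashira coupling, in which the bulky electron-rich phosphine should let the doubly ortho-substituted aryl bromide undergo oxidative addition near room temperature.

**Step 3**
Reactants: 4 trimethyl[(Ar)ethynyl]silane
Product: 5 (2-ethynyl-3-methylphenoxy)tri(propan-2-yl)silane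
Conditions: K2CO3 (0.2 equiv), MeOH/THF, 0 °C to rt
Reagents that add atoms: none
Why: Base-catalysed methanolysis of the alkynyl C–Si bond (protodesilylation) should leave the hindered aryl O–Si(i-Pr)3 ether untouched.

**Step 4**
Reactants: 6 cyclopentane-1,3-dione
Product: 7 2-[(dimethylamino)methylidene]cyclopentane-1,3-dione
Conditions: DMF dimethyl acetal, toluene, 60 °C
Reagents that add atoms: N,N-dimethylformamide dimethyl acetal, COC(OC)N(C)C
Why: Enaminone-forming condensation of the acidic C2 of the symmetric 1,3-dione with the amide acetal installs the future C1 as a masked formyl group without any regiochemical question.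

**Step 5**
Reactants: 7 2-[(dimethylamino)methylidene]cyclopentane-1,3-dione
Product: 9 2-chloro-5-oxocyclopent-1-ene-1-carbaldehyde, via chlorovinyl iminium chloride 8 (not isolated)
Conditions: (COCl)2 (1.1 equiv), CH2Cl2, 0 °C to rt; then H2O, NaOAc buffer, 0 °C
Reagents that add atoms: oxalyl chloride, O=C(Cl)C(=O)Cl; water, O
Why: Vilsmeier–Haack–Arnold-type activation, in which oxalyl chloride O-acylates the vinylogous amide, chloride displaces the activated oxygen to give iminium salt 8, and buffered hydrolysis releases the β-chloro enal; the two carbonyls of 7 are equivalent, so only one product can form.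

**Step 6**
Reactants: 5 (2-ethynyl-3-methylphenoxy)tri(propan-2-yl)silane; 9 2-chloro-5-oxocyclopent-1-ene-1-carbaldehyde
Product: 10 2-[(Ar)ethynyl]-5-oxocyclopent-1-ene-1-carbaldehyde
Conditions: Pd(PPh3)2Cl2 (3 mol%), CuI (5 mol%), Et3N (1.5 equiv), THF, 0 °C to rt
Reagents that add atoms: none
Why: Sonogashira coupling of a vinylogous acid chloride, whose C–Cl bond is activated towards oxidative addition to zerovalent palladium by the two conjugated carbonyl groups.

**Step 7**
Reactants: 10 2-[(Ar)ethynyl]-5-oxocyclopent-1-ene-1-carbaldehyde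
Product: 11 3-Ar-cyclopenta[c]pyran-7(6H)-one
Conditions: AgOTf (5 mol%), CH2Cl2, rt, dark
Reagents that add atoms: none
Why: π-Acid-catalysed 6-endo-dig cycloisomerisation of a 2-alkynyl enal, in which the formyl oxygen adds to the silver-activated alkyne to give a pyrylium ion that loses its acidic C5 proton and is protodemetalated at C4 to the neutral 4-alkylidene-4H-pyran, the 5-exo mode being disfavoured by the strain of a fused five–five oxacycle.

**Step 8**
Reactants: 11 3-Ar-cyclopenta[c]pyran-7(6H)-one
Product: 12 5-chloro-3-Ar-cyclopenta[c]pyran-7(6H)-one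
Conditions: NCS (1.0 equiv), MeCN, 0 °C, dark
Reagents that add atoms: N-chlorosuccinimide, O=C1CCC(=O)N1Cl
Why: Electrophilic chlorination at the terminus of the dienol ether O2–C3=C4–C4a=C5 (the position halogenated in azaphilones) should be favoured because attack at C5 passes through an aromatic pyrylium cation that then loses the C5 proton, while the C6 methylene does not enolise under neutral conditions.

**Step 9**
Reactants: 12 5-chloro-3-Ar-cyclopenta[c]pyran-7(6H)-one
Product: 13 6-acetyl-5-chloro-3-Ar-cyclopenta[c]pyran-7(6H)-one (enolised β-diketone)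
Conditions: MgBr2·OEt2 (2.5 equiv), i-Pr2NEt (3 equiv), 1-acetylbenzotriazole (1.2 equiv), CH2Cl2, rt; aq NH4Cl
Reagents that add atoms: 1-acetyl-1H-benzotriazole, CC(=O)n1nnc2ccccc12
Why: Soft-enolisation crossed Claisen C-acylation, in which magnesium coordination acidifies C6–H, the amine forms the enolate and the N-acylbenzotriazole acylates it at carbon, the magnesium β-diketonate chelate being the thermodynamic sink.

**Step 10**
Reactants: 13 6-acetyl-5-chloro-3-Ar-cyclopenta[c]pyran-7(6H)-one
Product: 14 (6S)-6-acetyl-5-chloro-6-hydroxy-3-Ar-cyclopenta[c]pyran-7(6H)-one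
Conditions: Ni(ClO4)2·6H2O (10 mol%), 4,6-dibenzofurandiyl-2,2'-bis(4-phenyloxazoline) (11 mol%, the enantiomer that delivers (6S)-14), 3-phenyl-2-(phenylsulfonyl)oxaziridine (1.2 equiv), 4 Å MS, CH2Cl2, rt
Reagents that add atoms: 3-phenyl-2-(phenylsulfonyl)oxaziridine, O=S(=O)(c1ccccc1)N1OC1c1ccccc1
Why: Catalytic enantioselective α-hydroxylation of a cyclic β-dicarbonyl compound, in which the diketonate chelates the divalent nickel–bis(oxazoline) complex and the oxaziridine transfers oxygen to C6 on the enolate face left open by the ligand phenyl groups (catalyst control of C6), with C5 blocked by chlorine and neutral conditions avoiding retro-Claisen cleavage.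

**Step 11**
Reactants: 14 (6S)-6-acetyl-5-chloro-6-hydroxy-3-Ar-cyclopenta[c]pyran-7(6H)-one
Product: 15 (7S)-5-chloro-7-hydroxy-7-methyl-3-Ar-6H-isochromene-6,8(7H)-dione
Conditions: Sc(OTf)3 (10 mol%), 4 Å MS, CH2Cl2, rt to 40 °C
Reagents that add atoms: none
Why: Proposed new method: Sc(OTf)3 binds the C6 hydroxyl and the acetyl oxygen of 14 in a five-membered chelate that holds the O–C6–C(acetyl)=O unit syn-periplanar and activates the acetyl carbonyl, so the ring acyl carbon (C7 of 14, C8 of 15), whose bond to C6 lies close to perpendicular to the acetyl plane, shifts suprafacially to the acetyl carbon while the carbinol collapses to the C6 ketone, which forms the C7–C8 bond. The closest known reaction type is the Lewis-acid-promoted α-ketol (acyloin) rearrangement with ring enlargement of 1-acylcycloalkanols, as in the D-homoannulation of 17-hydroxy-20-oxo steroids; new here are the migration of a carbonyl carbon inside a 2-acetyl-2-hydroxy ketone and the cyclopenta[c]pyranone substrate. Ring A is closed not by a cyclisation but by this 1,2-shift, a one-carbon enlargement of the five-membered carbocycle to the six-membered 2-hydroxy-2-methyl-1,3-dione. The new stereocentre C7 is controlled by C6 of 14: in the chelate the migrating carbon reaches the acetyl face on its own side, so (6S)-14 should be relayed to (7S)-15, and the indirect sequence of acetyl migration to the ring carbonyl followed by ring enlargement should converge on the same enantiomer as long as each shift passes through a chelate. The step needs the acyl carbon to migrate in preference to the chlorovinyl carbon C5, and the carbon-to-carbon shift to win over acyl transfer to oxygen and retro-Claisen loss of acetyl; the shifts are reversible and 15 is the isomer in which both ring carbonyls are conjugated with the pyran oxygen (C8 through C8a=C1, C6 through C5=C4a–C4=C3), chlorine lowers the migratory aptitude of C5, and the absence of base or nucleophile shuts off the oxygen-directed pathways.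

**Step 12**
Reactants: 16 octanoyl chloride; 17 (4S)-4-benzyl-1,3-oxazolidin-2-one
Product: 18 (4S)-4-benzyl-3-octanoyl-1,3-oxazolidin-2-one
Conditions: n-BuLi, THF, −78 °C; then 16, −78 to 0 °C
Reagents that add atoms: none
Why: N-Acylation of the lithiated Evans oxazolidinone by the acid chloride.

**Step 13**
Reactants: 18 (4S)-4-benzyl-3-octanoyl-1,3-oxazolidin-2-one
Product: 19 (4S)-4-benzyl-3-[(2S)-2-methyloctanoyl]-1,3-oxazolidin-2-one
Conditions: NaHMDS, THF, −78 °C; MeI, −78 to −40 °C
Reagents that add atoms: iodomethane, CI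
Why: Evans asymmetric alkylation, in which the chelated Z sodium enolate is methylated on the face opposite the C4 benzyl group; with the hexyl chain already on the enolate this sets the 2S centre.

**Step 14**
Reactants: 19 (4S)-4-benzyl-3-[(2S)-2-methyloctanoyl]-1,3-oxazolidin-2-one
Product: 20 (2S)-2-methyloctan-1-ol
Conditions: LiBH4, H2O (1 equiv), Et2O, 0 °C; aqueous work-up
Reagents that add atoms: none
Why: Reductive cleavage of the imide by hydride attack at the exocyclic carbonyl releases the auxiliary and leaves the α-stereocentre untouched.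

**Step 15**
Reactants: 20 (2S)-2-methyloctan-1-ol; 21 ethyl 2-(triphenylphosphoranylidene)propanoate
Product: 23 ethyl (2E,4S)-2,4-dimethyldec-2-enoate, via (2S)-2-methyloctanal 22 (not isolated)
Conditions: TEMPO (10 mol%), PhI(OAc)2 (1.1 equiv), CH2Cl2, rt; then 21 (2 equiv), rt
Reagents that add atoms: none
Why: TEMPO/PhI(OAc)2 oxidation to the aldehyde followed in the same flask by Wittig olefination with a stabilised α-methyl ylide should give the E trisubstituted enoate, and the non-basic conditions without isolation keep the α-stereocentre of 22 intact.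

**Step 16**
Reactants: 23 ethyl (2E,4S)-2,4-dimethyldec-2-enoate
Product: 24 (2E,4S)-2,4-dimethyldec-2-enoic acid
Conditions: LiOH·H2O, THF/MeOH/H2O, 40 °C; then 1 M HCl
Reagents that add atoms: lithium hydroxide, [Li+].[OH-]
Why: Saponification of the ester by acyl–oxygen cleavage.

**Step 17**
Reactants: 15 (7S)-5-chloro-7-hydroxy-7-methyl-3-Ar-6H-isochromene-6,8(7H)-dione; 24 (2E,4S)-2,4-dimethyldec-2-enoic acid
Product: 26 (7S)-5-chloro-7-methyl-3-Ar-6,8-dioxo-7,8-dihydro-6H-isochromen-7-yl (2E,4S)-2,4-dimethyldec-2-enoate, via acid chloride 25 (not isolated)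
Conditions: 24, (COCl)2, cat. DMF, CH2Cl2, 0 °C to rt, concentrate; then 15, DMAP (1.5 equiv), pyridine, CH2Cl2, 0 °C to rt
Reagents that add atoms: none
Why: Acid chloride formation and DMAP-catalysed acylation of the tertiary alcohol, the only free hydroxyl since the phenol is silylated; pyridine in place of a trialkylamine limits γ-deprotonation to a vinylketene that would erase the 4S centre.

**Step 18**
Reactants: 26 (7S)-5-chloro-7-methyl-3-Ar-6,8-dioxo-7,8-dihydro-6H-isochromen-7-yl (2E,4S)-2,4-dimethyldec-2-enoate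
Product: 27 (7S)-5-chloro-3-(2-hydroxy-6-methylphenyl)-7-methyl-6,8-dioxo-7,8-dihydro-6H-isochromen-7-yl (2E,4S)-2,4-dimethyldec-2-enoate
Conditions: HF·pyridine, THF/pyridine, 0 °C to rt
Reagents that add atoms: none
Why: Fluoride-mediated cleavage of the aryl silyl ether, driven by Si–F bond formation, under buffered conditions that should spare the tertiary enoate and the base-sensitive azaphilone.

**Compound list**

1 | 2-bromo-3-methylphenol | Cc1cccc(O)c1Br | starting material
2 | (2-bromo-3-methylphenoxy)tri(propan-2-yl)silane | Cc1cccc(O[Si](C(C)C)(C(C)C)C(C)C)c1Br | intermediate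
3 | ethynyltrimethylsilane | C#C[Si](C)(C)C | starting material
4 | trimethyl[(2-methyl-6-{[tri(propan-2-yl)silyl]oxy}phenyl)ethynyl]silane | Cc1cccc(O[Si](C(C)C)(C(C)C)C(C)C)c1C#C[Si](C)(C)C | intermediate
5 | (2-ethynyl-3-methylphenoxy)tri(propan-2-yl)silane | Cc1cccc(O[Si](C(C)C)(C(C)C)C(C)C)c1C#C | intermediate
6 | cyclopentane-1,3-dione | O=C1CCC(=O)C1 | starting material
7 | 2-[(dimethylamino)methylidene]cyclopentane-1,3-dione | CN(C)C=C1C(=O)CCC1=O | intermediate
8 | N-[(2-chloro-5-oxocyclopent-1-en-1-yl)methylidene]-N-methylmethanaminium chloride | C[N+](C)=CC1=C(Cl)CCC1=O.[Cl-] | intermediate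
9 | 2-chloro-5-oxocyclopent-1-ene-1-carbaldehyde | O=CC1=C(Cl)CCC1=O | intermediate
10 | 2-[(2-methyl-6-{[tri(propan-2-yl)silyl]oxy}phenyl)ethynyl]-5-oxocyclopent-1-ene-1-carbaldehyde | O=CC1=C(C#Cc2c(C)cccc2O[Si](C(C)C)(C(C)C)C(C)C)CCC1=O | intermediate
11 | 3-(2-methyl-6-{[tri(propan-2-yl)silyl]oxy}phenyl)cyclopenta[c]pyran-7(6H)-one | O=C1CC=C2C=C(c3c(C)cccc3O[Si](C(C)C)(C(C)C)C(C)C)OC=C12 | intermediate
12 | 5-chloro-3-(2-methyl-6-{[tri(propan-2-yl)silyl]oxy}phenyl)cyclopenta[c]pyran-7(6H)-one | O=C1CC(Cl)=C2C=C(c3c(C)cccc3O[Si](C(C)C)(C(C)C)C(C)C)OC=C12 | intermediate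
13 | 6-acetyl-5-chloro-3-(2-methyl-6-{[tri(propan-2-yl)silyl]oxy}phenyl)cyclopenta[c]pyran-7(6H)-one | CC(=O)C1C(=O)C2=COC(c3c(C)cccc3O[Si](C(C)C)(C(C)C)C(C)C)=CC2=C1Cl | intermediate
14 | (6S)-6-acetyl-5-chloro-6-hydroxy-3-(2-methyl-6-{[tri(propan-2-yl)silyl]oxy}phenyl)cyclopenta[c]pyran-7(6H)-one | CC(=O)[C@]1(O)C(=O)C2=COC(c3c(C)cccc3O[Si](C(C)C)(C(C)C)C(C)C)=CC2=C1Cl | intermediate
15 | (7S)-5-chloro-7-hydroxy-7-methyl-3-(2-methyl-6-{[tri(propan-2-yl)silyl]oxy}phenyl)-6H-isochromene-6,8(7H)-dione | O[C@@]1(C)C(=O)C2=COC(c3c(C)cccc3O[Si](C(C)C)(C(C)C)C(C)C)=CC2=C(Cl)C1=O | intermediate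
16 | octanoyl chloride | CCCCCCCC(=O)Cl | starting material
17 | (4S)-4-benzyl-1,3-oxazolidin-2-one | O=C1N[C@@H](Cc2ccccc2)CO1 | starting material
18 | (4S)-4-benzyl-3-octanoyl-1,3-oxazolidin-2-one | CCCCCCCC(=O)N1[C@@H](Cc2ccccc2)COC1=O | intermediate
19 | (4S)-4-benzyl-3-[(2S)-2-methyloctanoyl]-1,3-oxazolidin-2-one | CCCCCC[C@H](C)C(=O)N1[C@@H](Cc2ccccc2)COC1=O | intermediate
20 | (2S)-2-methyloctan-1-ol | CCCCCC[C@H](C)CO | intermediate
21 | ethyl 2-(triphenylphosphoranylidene)propanoate | CCOC(=O)C(C)=P(c1ccccc1)(c1ccccc1)c1ccccc1 | starting material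
22 | (2S)-2-methyloctanal | CCCCCC[C@H](C)C=O | intermediate
23 | ethyl (2E,4S)-2,4-dimethyldec-2-enoate | CCCCCC[C@H](C)/C=C(\C)C(=O)OCC | intermediate
24 | (2E,4S)-2,4-dimethyldec-2-enoic acid | CCCCCC[C@H](C)/C=C(\C)C(=O)O | intermediate
25 | (2E,4S)-2,4-dimethyldec-2-enoyl chloride | CCCCCC[C@H](C)/C=C(\C)C(=O)Cl | intermediate
26 | (7S)-5-chloro-7-methyl-3-(2-methyl-6-{[tri(propan-2-yl)silyl]oxy}phenyl)-6,8-dioxo-7,8-dihydro-6H-isochromen-7-yl (2E,4S)-2,4-dimethyldec-2-enoate | CCCCCC[C@H](C)/C=C(\C)C(=O)O[C@@]1(C)C(=O)C2=COC(c3c(C)cccc3O[Si](C(C)C)(C(C)C)C(C)C)=CC2=C(Cl)C1=O | intermediate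
27 | (7S)-5-chloro-3-(2-hydroxy-6-methylphenyl)-7-methyl-6,8-dioxo-7,8-dihydro-6H-isochromen-7-yl (2E,4S)-2,4-dimethyldec-2-enoate | CCCCCC[C@H](C)/C=C(\C)C(=O)O[C@@]1(C)C(=O)C2=COC(c3c(C)cccc3O)=CC2=C(Cl)C1=O | target

**Step count**

Total: 18 steps. Longest linear sequence: 11 steps (steps 1–3, 6–11, 17, 18).

**Three steps most likely to fail**

Step 11 (key step, proposed new method). The chlorovinyl carbon C5 may migrate in place of the acyl carbon, the acetyl group may shift to oxygen or be lost by retro-Claisen cleavage, or a non-chelated conformer may take part and erode the enantiomeric purity. The fallback uses the established azaphilone construction; it sets out from compound 5 and comes back to the route at compound 15. Vilsmeier formylation of 5-bromo-2-methylbenzene-1,3-diol would give 6-bromo-2,4-dihydroxy-3-methylbenzaldehyde F1. Sonogashira coupling of F1 with alkyne 5 (Pd(PPh3)2Cl2, CuI, Et3N, DMF) should give 2,4-dihydroxy-3-methyl-6-[(Ar)ethynyl]benzaldehyde F2. Copper-mediated enantioselective oxidative dearomatisation ([Cu(MeCN)4]PF6, (−)-sparteine, O2, i-Pr2NEt, CH2Cl2, −78 to −10 °C) hydroxylates the methyl-bearing ring carbon to the vinylogous acid (6R)-6-hydroxy-2-(hydroxymethylidene)-6-methyl-3-[(Ar)ethynyl]cyclohex-3-ene-1,5-dione F3. Buffered cycloisomerisation (aqueous KH2PO4/K2HPO4) then closes the pyran to (7R)-7-hydroxy-7-methyl-3-Ar-6H-isochromene-6,8(7H)-dione F4, which has the same spatial arrangement at C7 as 15. NCS in MeCN chlorinates C5 and gives 15, whose descriptor becomes 7S once chlorine is on C5.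

Step 10. Facial selectivity may be poor on this new β-diketone, the oxaziridine may attack the pyran enol ether, and the α-hydroxy β-diketone may lose acetyl on isolation. The fallback replaces asymmetric catalysis by resolution; it sets out from compound 13 and comes back at compound 14. Hydroxylation with the same oxaziridine under achiral Ni(acac)2 catalysis should give racemic 6-acetyl-5-chloro-6-hydroxy-3-Ar-cyclopenta[c]pyran-7(6H)-one F5. Preparative chiral-phase supercritical-fluid chromatography then separates 14 from its enantiomer (6R)-6-acetyl-5-chloro-6-hydroxy-3-Ar-cyclopenta[c]pyran-7(6H)-one F6, which is set aside.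

Step 9. The enolate of 12 is an aromatic oxido-pseudoazulene, so acylation may go to oxygen (giving an aromatic enol acetate) or twice. The fallback builds the acetyl group by aldol addition and oxidation; it sets out from compound 12 and comes back at compound 13. The lithium enolate of 12 (LiHMDS, THF, −78 °C) is added to acetaldehyde to give 5-chloro-6-(1-hydroxyethyl)-3-Ar-cyclopenta[c]pyran-7(6H)-one F7 as a diastereomer mixture. Dess–Martin oxidation of the secondary alcohol then gives β-diketone 13.

**Further compounds**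

F1 | step 11 | 6-bromo-2,4-dihydroxy-3-methylbenzaldehyde | O=Cc1c(O)c(C)c(O)cc1Br
F2 | step 11 | 2,4-dihydroxy-3-methyl-6-[(2-methyl-6-{[tri(propan-2-yl)silyl]oxy}phenyl)ethynyl]benzaldehyde | O=Cc1c(O)c(C)c(O)cc1C#Cc1c(C)cccc1O[Si](C(C)C)(C(C)C)C(C)C
F3 | step 11 | (6R)-6-hydroxy-2-(hydroxymethylidene)-6-methyl-3-[(2-methyl-6-{[tri(propan-2-yl)silyl]oxy}phenyl)ethynyl]cyclohex-3-ene-1,5-dione | O[C@@]1(C)C(=O)C(=CO)C(C#Cc2c(C)cccc2O[Si](C(C)C)(C(C)C)C(C)C)=CC1=O
F4 | step 11 | (7R)-7-hydroxy-7-methyl-3-(2-methyl-6-{[tri(propan-2-yl)silyl]oxy}phenyl)-6H-isochromene-6,8(7H)-dione | O[C@@]1(C)C(=O)C2=COC(c3c(C)cccc3O[Si](C(C)C)(C(C)C)C(C)C)=CC2=CC1=O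
F5 | step 10 | racemic 6-acetyl-5-chloro-6-hydroxy-3-(2-methyl-6-{[tri(propan-2-yl)silyl]oxy}phenyl)cyclopenta[c]pyran-7(6H)-one | CC(=O)C1(O)C(=O)C2=COC(c3c(C)cccc3O[Si](C(C)C)(C(C)C)C(C)C)=CC2=C1Cl
F6 | step 10 | (6R)-6-acetyl-5-chloro-6-hydroxy-3-(2-methyl-6-{[tri(propan-2-yl)silyl]oxy}phenyl)cyclopenta[c]pyran-7(6H)-one | CC(=O)[C@@]1(O)C(=O)C2=COC(c3c(C)cccc3O[Si](C(C)C)(C(C)C)C(C)C)=CC2=C1Cl
F7 | step 9 | 5-chloro-6-(1-hydroxyethyl)-3-(2-methyl-6-{[tri(propan-2-yl)silyl]oxy}phenyl)cyclopenta[c]pyran-7(6H)-one | CC(O)C1C(=O)C2=COC(c3c(C)cccc3O[Si](C(C)C)(C(C)C)C(C)C)=CC2=C1Cl
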